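The data stem from a simulated flask on assumed constants; noise was put on by code.

3 questions hung on one decision: what to charge in the next run so that its excess says something about exchange between the substrates.

- Thursday's: left-handed substrate 0.032 M; right-handed substrate 0.032 M; partner 2 equiv (fed, over 25 s); free catalyst 15 mol%; added ligand 13 mM; run made earlier; the fed solution adds 0.50 times the starting volume
- flask: left-handed substrate 0.016 M; partner 2.00 equiv (fed, over 25 s); free catalyst 15 mol%; added ligand 13 mM; right-handed substrate 0.016 M; time 3.0 min; the fed solution adds 0.50 times the starting volume

Thursday's run (percent of the left-handed substrate and right-handed substrate together charged)

| time / s | left-handed product / % | right-handed product / % |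
|---|---|---|
| 10.0 | 16.8 | 6.9 |
| 12.0 | 21.7 | 8.8 |
| 15.0 | 25.7 | 11.8 |
| 20.0 | 32.0 | 16.0 |

(each reading ± 1 percentage point)

- left-handed product and right-handed product together, in percent of the left-handed substrate and right-handed substrate charged together, at 3.0 min
- excess of left-handed product over right-handed product in the product at 3.0 min
- whether the exchange between left-handed substrate and right-handed substrate keeps pace with the reaction: how far the product's excess at 3.0 min gets from its value without exchange to its value with instant exchange (above 80 % keeps pace, below 20 % hardly takes part, else lags behind)

- free catalyst is single-handed; left-handed substrate and right-handed substrate are mirror images of each other, charged as a racemate, each of them at the stated concentration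
- amounts are per litre of the starting volume; all of the dose is in the solution fed
- an excess is the difference of the two amounts in percent of their sum
- an excess is below zero if the other one leads
- no earlier run changes the charge of free catalyst; that part of a forecast is a guess

At 10.0 s, the earliest reading, Thursday's run held left-handed to right-handed product at 2.43. I took this as a reading of the selectivity factor, supposing that both substrates meet the same catalyst and partner, so that dilution leaves it alone. As an excess that ratio is 41.8 %, with 1 percentage point of scatter on each reading, and I call it the ceiling excess, the excess of product formed from equal substrates. By 20.0 s Thursday's excess had sunk to 33.3 %, lower, but that fall could mean absent exchange or merely lagging exchange. I supposed that exchange needs neither catalyst nor partner, so its time stays while the reaction slows on dilution. I therefore halved both substrates and kept the equivalents of partner, its dosing time, the loading of free catalyst and the concentration of added ligand. My commitment went no further than a bracket: an excess near 41.8 % stands for exchange that keeps pace, one far below it for exchange that hardly takes part.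

The forecast gave 75 % of product, an excess of 21 %, well under my ceiling, and an exchange that hardly takes part, reading Thursday's run “as in plain kinetic resolution without exchange”.

The flask gave 83.7 % with an excess of 39.5 %, under my ceiling of 41.8 %, and the exchange keeps pace: the excess got 87 % of the way from 16.5 %, its value without exchange, to its value with instant exchange.

    free catalyst + added ligand ⇌ idle complex (K = 89.0 M⁻¹, k = 5.20 M⁻¹ s⁻¹)
    2 free catalyst → spent catalyst (k = 13.0 M⁻¹ s⁻¹)
    partner + free catalyst + right-handed substrate → free catalyst + right-handed product (k = 4800 M⁻² s⁻¹)
    left-handed substrate ⇌ right-handed substrate (k = 0.0800 s⁻¹)
    2 free catalyst ⇌ resting dimer (K = 25000 M⁻¹, k = 58.0 M⁻¹ s⁻¹)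
    partner + free catalyst + left-handed substrate → free catalyst + left-handed product (k = 12000 M⁻² s⁻¹)

In the flask the exchange relaxed with a half-life of 0.0722 min, both ways together and by this step alone, against 5.1 min for right-handed substrate by its step to right-handed product at 3.00 min. At that time left-handed and right-handed substrate stood at 8.06 % and 8.24 % of the two charged together. For the same flask with 0.500 equiv of partner the ceiling excess gave 41.8 % for the product; that computed neighbour held 42.1 % at a yield of 24.6 %, with partner, the limiting reagent, down to 1.6 % of its charge.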